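## Structural features

The target is a flavone: a benzo ring A fused to a 4-pyranone ring C (O1, C2, C3, C4, C4a, C8a), with aryl ring B joined to C2 through C1' and a methoxy group on C3. It has no stereocentre, stereogenic axis or configurable double bond, so no configuration has to be set and the question of enantiomers does not arise. Six oxygen substituents sit on the periphery: methyl ethers at C3, C7, C2' and C4', and free phenols at C6 and C5', each phenol ortho to a methoxy group. The fragile points are the two guaiacol-type phenols (readily oxidised as phenoxides in air), the pyranone C2 (adds strong nucleophiles with ring opening) and the methyl ethers (cleavable by Lewis acids). The real difficulty is regiochemical: two hydroxyls must stay distinct from four methoxyls on two electron-rich rings, and no step may methylate or demethylate the wrong oxygen. Rings A and B hide a repeat: C4a–C5–C6(OH)–C7(OMe)–C8–C8a(O1) and C1'–C6'–C5'(OH)–C4'(OMe)–C3'–C2'(OMe) are the same 2,4,5-trioxygenated phenyl unit, bonded through C4a and C1' to the two ends of the C4–C3(OMe)–C2 chain. They differ only in that the oxygen on C8a is the ring oxygen while the one on C2' is methylated. The key step uses this repeat by joining two copies of one arene to a three-carbon unit that already carries the C3 methoxy group, forming C4–C4a and C2–C1' in one operation.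

## Logic of the disconnections

11 ⇒ 9. The bonds cut are the aryl–oxygen bond C2'–OMe and the two acyl–oxygen bonds on the C6 and C5' oxygens. This reduces the only difference between rings A and B to a single bromine and keeps both phenols masked as hindered esters until the end. The forward step must replace an aryl bromide by methoxide and remove both esters without methylating a phenol or destroying the pyranone. It passes through 10, in which the esters are already gone.

9 ⇒ 8. The O1–C8a bond is cut, opening the pyranone to an acyclic 1,3-diketone whose two aryl ketone halves are identical. The gain is symmetry: either enol oxygen closing onto either ring gives the same chromone, so no site selection is needed. The forward step must join the enolate oxygen to one C–Br carbon while the second C–Br bond and both esters survive.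

8 ⇒ 3 + 3 + 6. Both aryl–carbonyl bonds, C4–C4a and C2–C1', are cut, releasing two molecules of one arene and a three-carbon diacid chloride that already bears the C3 methoxy group. This is the largest simplification of the plan: a 28-carbon diketone falls into a 12-carbon arene used twice and a 4-carbon unit. The forward step must acylate each arene once, para to its methoxy group and next to bromine, on two separate rings, and the α-alkoxy acyl chloride must not fragment. The half-reacted 7 is passed through.

6 ⇒ 5 ⇒ 4. Only functional groups change: the two C–Cl bonds go back to the diacid and the diacid goes back to the commercial diester. The demand is practical: 5 must be isolated without decarboxylation, and 6 must be freed of excess chlorinating agent and used at once.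

3 ⇒ 1 + 2. The acyl–oxygen bond of the ester is cut. The ester marks the future phenol oxygen as different from the methyl ether next to it, and it must survive a Lewis acid and a carbonate base.

## Other disconnections considered

Alternative 1: The cut is O1–C2, with iodine standing in for the C3 oxygen. It leads back to the ynone A2, built from two molecules of the aldehyde A1 (one homologated to the alkyne, added to the second, and the carbinol oxidised). In the forward key step, ICl at low temperature activates the triple bond of A2, the ortho-methoxy oxygen of the aroyl ring attacks C2 in a 6-endo-dig closure, chloride removes the methyl group and the 3-iodoflavone A3 results. Exchange of iodine for methoxy and hydrogenolysis of both benzyl ethers would finish.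
- In favour: this type of ring closure is closely precedented and mild, and the 2'-methoxy group is present from the start, so no late aryl methoxylation is needed.
- In favour: hydrogenolysis is a gentler end game than hot methoxide. On these three points the alternative is the better plan. It equals the chosen plan in using one aryl building block twice.
- Against: ICl may iodinate the very electron-rich rings of A2.
- Against: the ortho-methoxy group of the alkyne-bearing ring offers a competing 5-endo closure onto the other alkyne carbon (the benzofuran-forming mode).
- Against: exchanging the C3 iodine of A3 for methoxide is uncertain, because methoxide can add at C2 of a 3-halochromone.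
- Against: A1 is not a stock chemical.
- Comparison: on structure, both plans exploit the A/B repeat. On mechanism, the alternative fixes regiochemistry by tethering, whereas the chosen plan relies on para direction by a methoxy group. On step economy, about nine steps are expected against six.

Alternative 2: The cut is again O1–C8a, but as an oxidative C–H/O–H coupling, leading back to the unsymmetrical diketone A4 with a free ring-A phenol. In the forward key step, constant-current anodic oxidation (carbon anode, hexafluoroisopropanol, 2,6-lutidine) converts the phenol of A4 into a phenoxonium ion, the enol oxygen adds at the carbon para to the hydroxyl and loss of a proton gives A5. Methanolysis of the one ester would give the target.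
- In favour: no halogen, copper or Lewis acid is used, and the ring-A phenol needs no protection.
- In favour: both the C3 and C2' methoxy groups are in place, and the end game is one mild methanolysis. On the end game and on reagent mildness the alternative is the better plan. On carrying the C3 methoxy group in from the start it is equal.
- Against: A4 is unsymmetrical, so two different aryl halves must be made and joined by a crossed acylation, and the two-for-one economy is lost.
- Against: in the phenoxonium ion the carbon ortho to the hydroxyl (C5) is also activated and also gives a six-membered ring, so site selectivity rests on charge distribution alone.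
- Against: A5 is a para-alkoxyphenol and should be easier to oxidise than A4, so over-oxidation to quinoid material threatens. The trioxygenated ring B is itself oxidisable.
- Comparison: on structure, the chosen plan uses the repeat and this one does not. On mechanism, the same bond is formed, but the chosen plan fixes its position with a bromine. On step economy, seven to eight steps are expected against six.

Alternative 3: The cuts are C3–C4 and O1–C2, leading back to the salicylaldehyde A6 and the aroyl sulfoxonium ylide A7. In the forward key step, a Cp*Rh(III) catalyst with acetate activates the formyl C–H bond of A6 under direction by the phenol. The ylide A7 delivers a carbene with loss of the sulfoxide, migratory insertion forms C3–C4, and the resulting 2-hydroxyaryl diketone cyclodehydrates in the same pot to the flavone A8.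
- In favour: the annulation is catalytic, convergent and precedented on close relatives, and every ring oxygen is placed beforehand, so regiochemistry is unambiguous. On these points the alternative is the better plan.
- Against: A8 has hydrogen at C3, and an ylide carbon cannot bring the methoxy group. C3 hydroxylation and O-methylation must follow on a substrate with two electron-rich rings, and debenzylation comes after that.
- Against: A6 and A7 are different building blocks, each needing several steps, and rhodium is costly.
- Comparison: on structure, the chosen plan delivers the C3 methoxy group with the three-carbon unit, while this one adds it late. On mechanism, the alternative is the more certain C–C bond formation. On step economy, about ten steps are expected against six.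

Key step: step 4

Remark: the target is planar and achiral, so a single enantiomer is obtained by default and no step has to control configuration.

Remark: the arene, the dichloride and the diketone of the key step map atom for atom onto the target, so no structure needed correction. In the arene, C5 becomes C4a and C1', the C1 oxygen becomes 6-OH and 5'-OH, the C2 methoxy becomes 7-OMe and 4'-OMe, and C4–Br becomes C8a and C2'.

Remark: bromine is kept as the halogen because fluorine and chlorine would not undergo the late copper-mediated methoxylation and iodine would migrate under aluminium chloride. The pivalate is kept because a less hindered ester would not survive the carbonate step and a sulfonate would release a methylating agent on methanolysis.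

Remark: the plan is tightened at two points: excess oxalyl chloride is stripped before the key step because it would itself acylate 3, and the dichloride is added slowly to an excess of arene in dichloromethane to suppress decarbonylation.

## Route

Step 1
Reactants: 1 4-bromo-2-methoxyphenol; 2 pivaloyl chloride
Product: 3 4-bromo-2-methoxyphenyl pivalate
Conditions: Et3N (1.3 equiv), DMAP (5 mol %), CH2Cl2, 0 °C to rt
Reagents that add atoms: none
Why: Nucleophilic acyl substitution (DMAP-catalysed O-acylation of a phenol); the hindered ester marks the future free hydroxyl and should resist carbonate base later.

Step 2
Reactants: 4 dimethyl methoxymalonate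
Product: 5 methoxymalonic acid
Conditions: NaOH (2.2 equiv), H2O/MeOH, 0 °C to rt; HCl to pH 1 at 0 °C; EtOAc extraction, evaporation below 30 °C, drying in vacuo
Reagents that add atoms: sodium hydroxide, [Na+].[OH-]
Why: Saponification of a malonate diester (BAc2); cold acidification and cold concentration should avoid decarboxylation of the malonic acid.

Step 3
Reactants: 5 methoxymalonic acid
Product: 6 methoxymalonyl dichloride
Conditions: (COCl)2 (2.4 equiv), DMF (cat.), CH2Cl2, 0 °C to rt; volatiles and excess (COCl)2 stripped below 20 °C; used at once as a CH2Cl2 solution
Reagents that add atoms: oxalyl chloride, O=C(Cl)C(=O)Cl
Why: Acid chloride formation through the Vilsmeier-type chloroiminium species, which works at or below room temperature and so spares the heat-sensitive α-alkoxy malonyl unit.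

Step 4
Reactants: 3 4-bromo-2-methoxyphenyl pivalate (two molecules react; 2.5 equiv used, excess recovered); 6 methoxymalonyl dichloride
Product: 8 1,3-bis[2-bromo-4-methoxy-5-(pivaloyloxy)phenyl]-2-methoxypropane-1,3-dione, via monoacylated keto acid chloride 7 (not isolated)
Conditions: AlCl3 (6 equiv), CH2Cl2, 6 added dropwise at −10 °C, then to rt; quench on ice/1 M HCl
Reagents that add atoms: none
Why: Aluminium chloride activates one acyl chloride of 6 (as its donor–acceptor complex or acyl cation), which attacks C5 of 3 and, after loss of HCl, gives 7; the same events at the second acyl chloride with a second molecule of 3 give 8. The closest known reaction type is the twofold Friedel–Crafts acylation of anisole-type arenes by malonyl dichlorides to 1,3-diaryl-1,3-diketones. No ring is closed and no stereocentre is formed, since the central carbon of 8 carries two identical aroyl groups. The site is secured by the methoxy group, the strongest donor, whose para position is C5; C3 is shielded between methoxy and bromine, C6 is meta to the methoxy group, and the aluminium-complexed ester acts only as an inductive acceptor from the meta position. The two-to-one outcome is secured because the first aroyl group deactivates its own ring and its only free ortho carbon (C6) is not activated, so closure to an indanedione is disfavoured and the excess of 3 captures the second acyl chloride intermolecularly. Loss of carbon monoxide from the α-methoxy acyl cation is the main threat, but the oxocarbenium ion it would give has a carbonyl group on the cationic carbon and is poorly stabilised, and slow addition into excess arene in a non-ionising solvent at low temperature should keep trapping faster than fragmentation. No methoxy group ends up ortho to a ketone, so chelation-driven demethylation of the ring ethers has no handle.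

Step 5
Reactants: 8 1,3-bis[2-bromo-4-methoxy-5-(pivaloyloxy)phenyl]-2-methoxypropane-1,3-dione
Product: 9 2'-bromo-3,7,4'-trimethoxy-6,5'-bis(pivaloyloxy)flavone
Conditions: CuI (10 mol %), 1,10-phenanthroline (20 mol %), K2CO3 (2 equiv), dry DMF, 90 °C, Ar
Reagents that add atoms: none
Why: Intramolecular Ullmann-type O-arylation of the diketone enolate onto the C–Br bond ortho to the ketone closes the six-membered pyranone, a known route from 1-(2-bromoaryl)-1,3-diketones to flavones. C-arylation would need a four-membered ring, and the two bromoaryl groups are equivalent, so one product is expected. The hindered pivalates should survive anhydrous carbonate.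

Step 6
Reactants: 9 2'-bromo-3,7,4'-trimethoxy-6,5'-bis(pivaloyloxy)flavone
Product: 11 6,5'-dihydroxy-3,7,2',4'-tetramethoxyflavone (target), via bromoflavone diphenol 10 (not isolated)
Conditions: NaOMe (8 equiv), CuI (30 mol %), degassed MeOH/DMF 1:3, 100 °C, Ar; then 1 M HCl to pH 3
Reagents that add atoms: sodium methoxide, [Na+].[O-]C
Why: Methoxide first transesterifies both pivalates to give 10 as its bis-phenoxide, and copper(I)-catalysed Ullmann methoxylation then replaces the 2'-bromine, helped by the electron-poor pyranone carbon ortho to it. No methylating agent is formed, so the phenols stay free, and acidification should reclose any pyranone opened reversibly by methoxide.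

## Compound list

1 | 4-bromo-2-methoxyphenol | COc1cc(Br)ccc1O | starting material
2 | pivaloyl chloride | CC(C)(C)C(=O)Cl | starting material
3 | 4-bromo-2-methoxyphenyl pivalate | COc1cc(Br)ccc1OC(=O)C(C)(C)C | intermediate
4 | dimethyl methoxymalonate | COC(C(=O)OC)C(=O)OC | starting material
5 | methoxymalonic acid | COC(C(=O)O)C(=O)O | intermediate
6 | methoxymalonyl dichloride | COC(C(=O)Cl)C(=O)Cl | intermediate
7 | 3-[2-bromo-4-methoxy-5-(pivaloyloxy)phenyl]-2-methoxy-3-oxopropanoyl chloride (racemic, not isolated) | COC(C(=O)Cl)C(=O)c1cc(OC(=O)C(C)(C)C)c(OC)cc1Br | intermediate
8 | 1,3-bis[2-bromo-4-methoxy-5-(pivaloyloxy)phenyl]-2-methoxypropane-1,3-dione | COC(C(=O)c1cc(OC(=O)C(C)(C)C)c(OC)cc1Br)C(=O)c1cc(OC(=O)C(C)(C)C)c(OC)cc1Br | intermediate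
9 | 2'-bromo-3,7,4'-trimethoxy-6,5'-bis(pivaloyloxy)flavone | COc1cc(Br)c(-c2oc3cc(OC)c(OC(=O)C(C)(C)C)cc3c(=O)c2OC)cc1OC(=O)C(C)(C)C | intermediate
10 | 2'-bromo-6,5'-dihydroxy-3,7,4'-trimethoxyflavone (not isolated) | COc1cc(Br)c(-c2oc3cc(OC)c(O)cc3c(=O)c2OC)cc1O | intermediate
11 | 6,5'-dihydroxy-3,7,2',4'-tetramethoxyflavone | COc1cc(OC)c(-c2oc3cc(OC)c(O)cc3c(=O)c2OC)cc1O | target

## Step count and least certain steps

Total step count: 6. Longest linear sequence: 5 steps (4 → 5 → 6 → 8 → 9 → 11; the arene branch 1 → 3 joins at step 4).

Step 4 (key step). The most likely failure is loss of carbon monoxide from the α-methoxy acyl cation before it is trapped, so that the arene is alkylated by the resulting oxocarbenium ion and one carbon is lost. This is the usual behaviour of alkoxyacetyl chlorides under aluminium chloride, and only the acyl substituent on the cationic carbon argues against it here. Lewis-acid cleavage of the pivalate (fragmentation of the pivaloyl cation), cleavage of the central methyl ether in the aluminium chelate of the product, and stalling after the first acylation are secondary risks. Fallback: starting from 3, the twofold acylation is run with unsubstituted malonyl dichloride (ClC(=O)CC(=O)Cl) and AlCl3, whose acyl cation has no such fragmentation path, to give 1,3-bis[2-bromo-4-methoxy-5-(pivaloyloxy)phenyl]propane-1,3-dione F1. The methoxy group is then placed on the central carbon by oxidative α-alkoxylation of the β-diketone with iodosylbenzene and BF3·OEt2 in methanol, which returns to the route at 8.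

Step 6. The most likely failure is slow substitution: methanolysis of the 5'-ester puts a phenoxide para to the bromine and makes the ring electron-rich. Reductive loss of bromine, irreversible cleavage of the methoxide-opened pyranone and aerial oxidation of the phenoxides could then compete. Fallback: starting from 9, the bromine is replaced by palladium-catalysed C–O coupling with methanol (bulky biarylphosphine palladium precatalyst, Cs2CO3, MeOH in toluene, 70 °C), where oxidative addition does not need an electron-poor ring. This gives 3,7,2',4'-tetramethoxy-6,5'-bis(pivaloyloxy)flavone F2; partial ester loss at this stage is harmless. K2CO3 in methanol at room temperature then removes both esters and returns to the route at 11.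

Step 5. The most likely failure is premature loss of a pivalate under carbonate in hot DMF, which places a phenoxide para to the C–Br bond and slows the closure. Base-induced C–C cleavage of the α-methoxy diketone and sluggish reaction of the twisted, weakly enolised diketone are further risks. Fallback: starting from 8, ring closure and methoxylation are merged in one operation with CuI (0.5 equiv) and NaOMe in degassed MeOH/DMF at 100 °C. The esters are cleaved deliberately first, to 1,3-bis(2-bromo-5-hydroxy-4-methoxyphenyl)-2-methoxypropane-1,3-dione F3 in the flask, which cyclises to 10 and is methoxylated. Because 8 is symmetric, the opposite order of the two C–O bond formations converges on the same flavone. The route is rejoined at 11 and 9 is bypassed.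

Step 3. The most likely failure is decomposition of the reagent: decarboxylation of 5 during drying, or loss of HCl from 6 to a chlorocarbonyl ketene that oligomerises, both favoured by heat and by acid. Fallback: starting from 4, saponification with exactly two equivalents of KOH in methanol and evaporation gives dipotassium methoxymalonate F4. This is suspended in CH2Cl2 and treated with oxalyl chloride and catalytic DMF at 0 °C; filtration delivers a solution of 6 without passing through the free acid 5 and without generating HCl, and the route is rejoined at 6.

## Further compounds

F1 | step 4 | 1,3-bis[2-bromo-4-methoxy-5-(pivaloyloxy)phenyl]propane-1,3-dione | COc1cc(Br)c(C(=O)CC(=O)c2cc(OC(=O)C(C)(C)C)c(OC)cc2Br)cc1OC(=O)C(C)(C)C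
F2 | step 6 | 3,7,2',4'-tetramethoxy-6,5'-bis(pivaloyloxy)flavone | COc1cc(OC)c(-c2oc3cc(OC)c(OC(=O)C(C)(C)C)cc3c(=O)c2OC)cc1OC(=O)C(C)(C)C
F3 | step 5 | 1,3-bis(2-bromo-5-hydroxy-4-methoxyphenyl)-2-methoxypropane-1,3-dione | COC(C(=O)c1cc(O)c(OC)cc1Br)C(=O)c1cc(O)c(OC)cc1Br
F4 | step 3 | dipotassium methoxymalonate | COC(C(=O)[O-])C(=O)[O-].[K+].[K+]
A1 | alternative 1 | 5-(benzyloxy)-2,4-dimethoxybenzaldehyde | COc1cc(OC)c(OCc2ccccc2)cc1C=O
A2 | alternative 1 | 1,3-bis[5-(benzyloxy)-2,4-dimethoxyphenyl]prop-2-yn-1-one | COc1cc(OC)c(OCc2ccccc2)cc1C#CC(=O)c1cc(OCc2ccccc2)c(OC)cc1OC
A3 | alternative 1 | 6,5'-bis(benzyloxy)-3-iodo-7,2',4'-trimethoxyflavone | COc1cc(OC)c(-c2oc3cc(OC)c(OCc4ccccc4)cc3c(=O)c2I)cc1OCc1ccccc1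
A4 | alternative 2 | 1-(3-hydroxy-4-methoxyphenyl)-2-methoxy-3-[2,4-dimethoxy-5-(pivaloyloxy)phenyl]propane-1,3-dione | COc1ccc(C(=O)C(OC)C(=O)c2cc(OC(=O)C(C)(C)C)c(OC)cc2OC)cc1O
A5 | alternative 2 | 6-hydroxy-3,7,2',4'-tetramethoxy-5'-(pivaloyloxy)flavone | CC(C)(C)C(=O)Oc1cc(-c2oc3cc(OC)c(O)cc3c(=O)c2OC)c(OC)cc1OC
A6 | alternative 3 | 5-(benzyloxy)-2-hydroxy-4-methoxybenzaldehyde | COc1cc(O)c(C=O)cc1OCc1ccccc1
A7 | alternative 3 | 1-[5-(benzyloxy)-2,4-dimethoxyphenyl]-2-[dimethyl(oxo)-λ6-sulfanylidene]ethan-1-one | COc1cc(OC)c(C(=O)C=S(C)(C)=O)cc1OCc1ccccc1
A8 | alternative 3 | 6,5'-bis(benzyloxy)-7,2',4'-trimethoxyflavone | COc1cc(OC)c(-c2cc(=O)c3cc(OCc4ccccc4)c(OC)cc3o2)cc1OCc1ccccc1
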